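**Retrosynthetic overview**
1. Target ⇐ its tri-O-methyl ether (BBr3 demethylation as the last step).
2. Tri-O-methyl macrocycle ⇐ open-chain 3-aryloxy-2-pyrone carrying an α-substituted vinyl sulfone: intramolecular Diels–Alder, then loss of CO2 and PhSO2H, so that ring D (the ortho-phenylene) and the 17-membered ring form in the same operation.
3. Vinyl sulfone ⇐ ring-A aldehyde (propargylation, benzylic deoxygenation, Markovnikov hydrosulfonylation); pyronyl ether ⇐ ring-C phenol + 3-bromo-2-pyrone (Cu C–O coupling).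
4. A–B–C backbone ⇐ B-alkyl Suzuki coupling of an o-vanillin-derived vinylphenol with a ring-B aryl chloride, itself from Ullmann coupling of 3-bromo-4,5-dimethoxybenzaldehyde with 4-chlorophenol.
5. Ring order: rings A, B and C are bought; ring D and the macrocycle are made last, together.

Assumption: the SMILES has no stereocentre and no defined axis, so the target is treated as achiral (macrocycle taken as conformationally mobile) and no stereocontrol is needed.

**Route**

Step 1
Reactants: 1 3-bromo-4,5-dimethoxybenzaldehyde; 2 4-chlorophenol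
Product: 3 3-(4-chlorophenoxy)-4,5-dimethoxybenzaldehyde
Conditions: CuI (10 mol%), N,N-dimethylglycine·HCl (30 mol%), Cs2CO3 (2 equiv), 1,4-dioxane, 100 °C
Reagents that add atoms: none
Why: Ullmann-type Cu-catalysed diaryl ether coupling in which the Ar–Br bond of 1 reacts while the Ar–Cl bond of 2 is inert to copper at this temperature, so the chloride is kept as the handle for step 3.

Step 2
Reactants: 4 2-hydroxy-3-methoxybenzaldehyde (o-vanillin)
Product: 5 2-ethenyl-6-methoxyphenol
Conditions: Ph3PCH3Br (2.3 equiv), KOtBu (2.3 equiv), THF, 0 °C to rt; aq. NH4Cl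
Reagents that add atoms: methyltriphenylphosphonium bromide, C[P+](c1ccccc1)(c1ccccc1)c1ccccc1.[Br-]
Why: Wittig methylenation with excess ylide (one equivalent of base is consumed by the phenol) is a standard way to an ortho-vinylphenol and creates no stereocentre.

Step 3
Reactants: 5 2-ethenyl-6-methoxyphenol; 3 3-(4-chlorophenoxy)-4,5-dimethoxybenzaldehyde
Product: 7 3-{4-[2-(2-hydroxy-3-methoxyphenyl)ethyl]phenoxy}-4,5-dimethoxybenzaldehyde, via bis-9-BBN adduct 6 (not isolated)
Conditions: 5 (1.3 equiv), 9-BBN (just under 2 equiv per 5), THF, 0 °C to rt; then 3, Pd(OAc)2 (3 mol%), SPhos (6 mol%), K3PO4 (3 equiv), H2O, 65 °C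
Reagents that add atoms: none
Why: B-alkyl Suzuki–Miyaura coupling in which anti-Markovnikov hydroboration of the styrene (the phenol O–H uses up the first B–H, so no hydride is left for the aldehyde of 3) gives a primary alkylborane that SPhos-ligated Pd couples with the electron-rich aryl chloride, giving the saturated CH2CH2 bridge directly without a hydrogenation.

Step 4
Reactants: 7 3-{4-[2-(2-hydroxy-3-methoxyphenyl)ethyl]phenoxy}-4,5-dimethoxybenzaldehyde; 8 3-bromo-2H-pyran-2-one
Product: 9 4,5-dimethoxy-3-{4-[2-(3-methoxy-2-{[2-oxo-2H-pyran-3-yl]oxy}phenyl)ethyl]phenoxy}benzaldehyde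
Conditions: CuI (10 mol%), picolinic acid (20 mol%), K3PO4 (2 equiv), DMSO, 70 °C
Reagents that add atoms: none
Why: Ullmann-type Cu-catalysed C(sp2)–O coupling of a phenol with a vinylic bromide, relying on 3-bromo-2-pyrone behaving as an α-bromo-enoate electrophile that is substituted at C3 with the ring intact and on the picolinic acid/K3PO4 system that tolerates ortho,ortho'-disubstituted phenols; this electrophile/phenol pairing is untested.

Step 5
Reactants: 9 4,5-dimethoxy-3-{4-[2-(3-methoxy-2-{[2-oxo-2H-pyran-3-yl]oxy}phenyl)ethyl]phenoxy}benzaldehyde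
Product: 10 3-(2-{2-[4-(5-(1-hydroxybut-3-yn-1-yl)-2,3-dimethoxyphenoxy)phenyl]ethyl}-6-methoxyphenoxy)-2H-pyran-2-one (racemic)
Conditions: propargyl bromide (1.5 equiv), Zn dust (2 equiv), THF, 0 °C to rt; then sat. aq. NH4Cl
Reagents that add atoms: propargyl bromide, C#CCBr
Why: Zinc Barbier propargylation in which the allenylzinc formed in the flask adds by SE2' to the aldehyde, the only electrophile of that reactivity (the pyrone lactone is untouched), giving the homopropargylic alcohol whose racemic carbinol centre is removed in step 6.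

Step 6
Reactants: 10 3-(2-{2-[4-(5-(1-hydroxybut-3-yn-1-yl)-2,3-dimethoxyphenoxy)phenyl]ethyl}-6-methoxyphenoxy)-2H-pyran-2-one
Product: 11 3-(2-{2-[4-(5-(but-3-yn-1-yl)-2,3-dimethoxyphenoxy)phenyl]ethyl}-6-methoxyphenoxy)-2H-pyran-2-one
Conditions: Et3SiH (3 equiv), CF3CO2H (10 equiv), CH2Cl2, 0 °C
Reagents that add atoms: none
Why: Ionic hydrogenation of a benzylic alcohol, where ionisation is easy because the cation is para to a methoxy group and hydride transfer from the silane gives the CH2, while the terminal alkyne, the diaryl ethers and the acid-stable pyrone are left alone at 0 °C.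

Step 7
Reactants: 11 3-(2-{2-[4-(5-(but-3-yn-1-yl)-2,3-dimethoxyphenoxy)phenyl]ethyl}-6-methoxyphenoxy)-2H-pyran-2-one
Product: 12 3-(2-{2-[4-(5-[3-(benzenesulfonyl)but-3-en-1-yl]-2,3-dimethoxyphenoxy)phenyl]ethyl}-6-methoxyphenoxy)-2H-pyran-2-one
Conditions: PhSO2H (1.5 equiv, freshly liberated from its sodium salt), Pd(PPh3)4 (5 mol%), THF, 60 °C
Reagents that add atoms: benzenesulfinic acid, O=S(O)c1ccccc1
Why: Pd(0)-catalysed Markovnikov hydrosulfonylation of a terminal alkyne puts the sulfonyl group on the internal carbon, turning the unreactive alkyne into an electron-poor 1,1-disubstituted vinyl sulfone that serves as a regiochemically biased alkyne equivalent.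

Step 8
Reactants: 12 3-(2-{2-[4-(5-[3-(benzenesulfonyl)but-3-en-1-yl]-2,3-dimethoxyphenoxy)phenyl]ethyl}-6-methoxyphenoxy)-2H-pyran-2-one
Product: 15 tri-O-methyl ether of the target macrocycle, via bridged lactone sulfone 13 (not isolated), via sulfonylcyclohexadiene 14 (not isolated)
Conditions: 1,2-Cl2C6H4 (1 mM, syringe-pump addition), BHT (cat.), 180 °C, Ar
Reagents that add atoms: none
Why: Intramolecular normal-demand Diels–Alder reaction of the electron-rich 3-aryloxy-2-pyrone with the vinyl sulfone, followed by retro-Diels–Alder loss of CO2 and aromatising elimination of PhSO2H, in which the nucleophilic pyrone C6 bonds to the electrophilic CH2 terminus so the sulfonyl-bearing carbon bonds to C3 (O and CH2CH2 end up ortho), closing the 17-membered ring and creating ring D together, with no stereocentre surviving.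

Step 9
Reactants: 15 tri-O-methyl ether of the target macrocycle
Product: 16 target trihydroxy macrocyclic bis(bibenzyl) (CNP0290892.0)
Conditions: BBr3 (8 equiv), CH2Cl2, −78 °C to rt; then ice-water
Reagents that add atoms: none
Why: BBr3 cleavage of aryl methyl ethers (Lewis acid–base adduct, then SN2 attack of bromide on methyl) is selective for O–CH3 over the diaryl ether bonds and frees the three phenols.

**Compound list**
1 | 3-bromo-4,5-dimethoxybenzaldehyde | O=Cc1cc(Br)c(OC)c(OC)c1 | starting material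
2 | 4-chlorophenol | Oc1ccc(Cl)cc1 | starting material
3 | 3-(4-chlorophenoxy)-4,5-dimethoxybenzaldehyde | O=Cc1cc(Oc2ccc(Cl)cc2)c(OC)c(OC)c1 | intermediate
4 | 2-hydroxy-3-methoxybenzaldehyde (o-vanillin) | COc1cccc(C=O)c1O | starting material
5 | 2-ethenyl-6-methoxyphenol | COc1cccc(C=C)c1O | intermediate
6 | 9-{2-[2-(9-borabicyclo[3.3.1]nonan-9-yloxy)-3-methoxyphenyl]ethyl}-9-borabicyclo[3.3.1]nonane (bis-9-BBN adduct of 5, formed in the flask) | COc1cccc(CCB2C3CCCC2CCC3)c1OB1C2CCCC1CCC2 | intermediate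
7 | 3-{4-[2-(2-hydroxy-3-methoxyphenyl)ethyl]phenoxy}-4,5-dimethoxybenzaldehyde | O=Cc1cc(Oc2ccc(CCc3cccc(OC)c3O)cc2)c(OC)c(OC)c1 | intermediate
8 | 3-bromo-2H-pyran-2-one | O=C1OC=CC=C1Br | starting material
9 | 4,5-dimethoxy-3-{4-[2-(3-methoxy-2-{[2-oxo-2H-pyran-3-yl]oxy}phenyl)ethyl]phenoxy}benzaldehyde | O=Cc1cc(Oc2ccc(CCc3cccc(OC)c3OC3=CC=COC3=O)cc2)c(OC)c(OC)c1 | intermediate
10 | 3-(2-{2-[4-(5-(1-hydroxybut-3-yn-1-yl)-2,3-dimethoxyphenoxy)phenyl]ethyl}-6-methoxyphenoxy)-2H-pyran-2-one (racemic) | C#CCC(O)c1cc(Oc2ccc(CCc3cccc(OC)c3OC3=CC=COC3=O)cc2)c(OC)c(OC)c1 | intermediate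
11 | 3-(2-{2-[4-(5-(but-3-yn-1-yl)-2,3-dimethoxyphenoxy)phenyl]ethyl}-6-methoxyphenoxy)-2H-pyran-2-one | C#CCCc1cc(Oc2ccc(CCc3cccc(OC)c3OC3=CC=COC3=O)cc2)c(OC)c(OC)c1 | intermediate
12 | 3-(2-{2-[4-(5-[3-(benzenesulfonyl)but-3-en-1-yl]-2,3-dimethoxyphenoxy)phenyl]ethyl}-6-methoxyphenoxy)-2H-pyran-2-one | C=C(CCc1cc(Oc2ccc(CCc3cccc(OC)c3OC3=CC=COC3=O)cc2)c(OC)c(OC)c1)S(=O)(=O)c1ccccc1 | intermediate
13 | Diels–Alder adduct: 2-oxabicyclo[2.2.2]oct-7-en-3-one inside the macrocycle; bridgehead C4 carries the ring-C aryloxy oxygen, C5 carries PhSO2 and the CH2CH2 link to ring A (diastereomer mixture, formed in the flask) | O=C1OC2C=CC1(Oc4c(OC)cccc4CCc5ccc(cc5)Oc6cc(CC3)cc(OC)c6OC)C3(S(=O)(=O)c7ccccc7)C2 | intermediate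
14 | cyclohexa-1,3-diene from loss of CO2 from 13: C1 carries the ring-C aryloxy oxygen, C6 carries PhSO2 and the CH2CH2 link to ring A (racemic, formed in the flask) | COc1cccc(CCc2ccc(cc2)Oc2cc(CC3)cc(OC)c2OC)c1OC1=CC=CCC13S(=O)(=O)c1ccccc1 | intermediate
15 | tri-O-methyl ether of the target: ring A 1,2-dimethoxy-3-aryloxy-5-alkyl, ring B 1,4-phenylene, ring C 1-alkyl-2-aryloxy-3-methoxy, ring D 1,2-phenylene; links A–O–B, B–CH2CH2–C, C–O–D, D–CH2CH2–A (17-membered ring) | COc1cc2cc(c1OC)Oc1ccc(cc1)CCc1cccc(OC)c1Oc1ccccc1CC2 | intermediate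
16 | target trihydroxy macrocyclic bis(bibenzyl), CNP0290892.0 (achiral) | Oc1cc2cc(c1O)Oc1ccc(cc1)CCc1cccc(O)c1Oc1ccccc1CC2 | target

**Totals**
Total step count: 9. Longest linear sequence: 8 steps (1, 3, 4, 5, 6, 7, 8, 9); step 2 runs in parallel.

**Three steps most likely to fail, with fallbacks**

Step 8 (macrocyclising Diels–Alder cascade). Risks are oligomerisation at the concentration needed for a useful rate, the low dienophilicity of a 1,1-disubstituted vinyl sulfone, and the other regiochemistry, which would give the meta-bridged 18-membered isomer. The fallback gives up the cycloaddition. It sets out from 7: SNAr of the phenol with 2-fluorobenzaldehyde (K2CO3, DMF, 130 °C) gives 2-{2-[2-(4-{5-formyl-2,3-dimethoxyphenoxy}phenyl)ethyl]-6-methoxyphenoxy}benzaldehyde F1. Intramolecular McMurry coupling (TiCl4, Zn, pyridine, THF, reflux, high dilution) gives the macrocyclic stilbene F2. Hydrogenation (H2, Pd/C, EtOAc) then gives 15, where the route is rejoined before step 9.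

Step 4 (pyronylation of a hindered phenol). Risks are slow coupling at the di-ortho-substituted phenoxide and base-induced opening of the pyrone. The fallback reverses the polarity and installs the pyrone first. It sets out from 3 and replaces steps 2 to 4: commercial 3-hydroxy-2H-pyran-2-one and 2-fluoro-3-methoxybenzaldehyde react by SNAr (K2CO3, DMF, 80 °C) to give 3-methoxy-2-[(2-oxo-2H-pyran-3-yl)oxy]benzaldehyde F3. Wittig methylenation (Ph3PCH3Br, KOtBu, THF, −78 to 0 °C) gives 3-(2-ethenyl-6-methoxyphenoxy)-2H-pyran-2-one F4, which is kept below 70 °C to avoid cycloaddition onto its own vinyl group. Hydroboration with 9-BBN (THF, rt) gives the B-alkyl-9-BBN adduct F5, not isolated, and Suzuki coupling of it with 3 (Pd(OAc)2, SPhos, K3PO4, THF/H2O, 60 °C) gives 9, where the route is rejoined.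

Step 7 (Markovnikov hydrosulfonylation). Risks are incomplete regiocontrol, the instability of the free sulfinic acid, and reversible sulfinate addition to the pyrone. The fallback makes the C–S bond at the sulfide oxidation level. It sets out from 11: Pd(OAc)2-catalysed Markovnikov hydrothiolation with PhSH (THF, 40 °C, short reaction time to avoid alkene migration) gives the 2-(phenylsulfanyl)alkene F6. Oxidation with mCPBA (2.2 equiv, CH2Cl2, 0 °C) then gives 12, where the route is rejoined.

**Further compounds**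
F1 | step 8 | 2-{2-[2-(4-{5-formyl-2,3-dimethoxyphenoxy}phenyl)ethyl]-6-methoxyphenoxy}benzaldehyde | O=Cc1ccccc1Oc1c(OC)cccc1CCc1ccc(cc1)Oc1cc(C=O)cc(OC)c1OC
F2 | step 8 | macrocyclic stilbene: 15 with CH=CH in place of the CH2CH2 between ring D and ring A (E/Z not defined) | COc1cc2cc(c1OC)Oc1ccc(cc1)CCc1cccc(OC)c1Oc1ccccc1C=C2
F3 | step 4 | 3-methoxy-2-[(2-oxo-2H-pyran-3-yl)oxy]benzaldehyde | O=Cc1cccc(OC)c1OC1=CC=COC1=O
F4 | step 4 | 3-(2-ethenyl-6-methoxyphenoxy)-2H-pyran-2-one | C=Cc1cccc(OC)c1OC1=CC=COC1=O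
F5 | step 4 | 3-{2-[2-(9-borabicyclo[3.3.1]nonan-9-yl)ethyl]-6-methoxyphenoxy}-2H-pyran-2-one | COc1cccc(CCB2C3CCCC2CCC3)c1OC1=CC=COC1=O
F6 | step 7 | 3-(2-{2-[4-(2,3-dimethoxy-5-[3-(phenylsulfanyl)but-3-en-1-yl]phenoxy)phenyl]ethyl}-6-methoxyphenoxy)-2H-pyran-2-one | C=C(CCc1cc(Oc2ccc(CCc3cccc(OC)c3OC3=CC=COC3=O)cc2)c(OC)c(OC)c1)Sc1ccccc1
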